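**Plan**
- Names: ring A = guaiacyl ring on benzofuran C2; ring B = benzo ring of the dihydrobenzofuran; ring C = phenol ring of the diol arm; ring D = guaiacyl ring on carbinol C7 (C8 = neighbouring methine, C9 = its CH2OH); lactone = O1, C2(=O), C3, C4, C5.
- Cuts, in order: lactone C3–CH2(ring C); lactone O1–C5; the two ring bonds of a cyclobutanone and the ring B–allyl bond; benzofuran O1–C2; last, C7–C8 of one anti-aldol diol that serves both halves.
- Enabling feature: with O1 deleted, the γ-butyrolactone is a cyclobutanone in which C4, carrying the ring B benzyl group, lies on a local mirror plane between two equivalent CH2 groups (lactone C3 and C5), so one oxygen insertion closes the lactone and creates C4.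
- Forward: arylacetic acid from 5-bromo-o-vanillin, anti-aldol with O-benzylvanillin, diol; branch one closes the dihydrofuran ring, then allylation, cyclobutanone, lactone; branch two turns Br into CH2Br; enolate alkylation joins them; three deprotections.
- Stereochemistry: the oxazolidinone auxiliary sets C8 of both halves and C7; benzofuran C2 comes from invertive ring closure; lactone C4 from the chiral scandium catalyst; lactone C3 from trans alkylation.

Key step: step 13

Remark (aldol): the magnesium-chelated Z-enolate is assumed to react on the face opposite the auxiliary benzyl group, as in enolate alkylation; hence the (S)-auxiliary.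
Remark (key step): which ligand antipode delivers 4S is to be fixed on a model 3-benzylcyclobutanone; the two enantiomeric pipecolic series are equally accessible.
Abbreviations in names: TBS = tert-butyldimethylsilyl; BF = (2R,3S)-2-[4-(benzyloxy)-3-methoxyphenyl]-7-methoxy-3-[(TBS-oxy)methyl]-2,3-dihydro-1-benzofuran-5-yl; DP = (1S,2S)-1-[4-(benzyloxy)-3-methoxyphenyl]-1,3-bis(TBS-oxy)propan-2-yl.

**Route**

Step 1
Reactants: 1 5-bromo-2-hydroxy-3-methoxybenzaldehyde
Product: 2 2-(allyloxy)-5-bromo-3-methoxybenzaldehyde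
Conditions: allyl bromide, K2CO3, DMF, rt
Reagents that add atoms: allyl bromide, C=CCBr
Why: Williamson etherification of the phenoxide with allyl bromide; the aldehyde and the aryl bromide are not affected.

Step 2
Reactants: 2 2-(allyloxy)-5-bromo-3-methoxybenzaldehyde
Product: 4 2-[2-(allyloxy)-5-bromo-3-methoxyphenyl]acetonitrile, via the N-(1-tosylvinyl)formamide 3 (not isolated)
Conditions: TosMIC, t-BuOK, DME, −40 °C; then MeOH, reflux
Reagents that add atoms: TosMIC (p-toluenesulfonylmethyl isocyanide), Cc1ccc(cc1)S(=O)(=O)C[N+]#[C-]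
Why: van Leusen reductive cyanation: the TosMIC anion adds to the aldehyde, the resulting oxazoline opens to the N-(1-tosylvinyl)formamide, and methanolysis of the formyl group followed by loss of sulfinate should leave the one-carbon-homologated arylacetonitrile.

Step 3
Reactants: 4 2-[2-(allyloxy)-5-bromo-3-methoxyphenyl]acetonitrile
Product: 5 2-[2-(allyloxy)-5-bromo-3-methoxyphenyl]acetic acid
Conditions: KOH, EtOH/H2O, reflux; then aq HCl
Reagents that add atoms: potassium hydroxide, [K+].[OH-]; water, O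
Why: Alkaline nitrile hydrolysis via the primary amide; the aryl bromide and the allyl ether do not react with hydroxide under these conditions.

Step 4
Reactants: 5 2-[2-(allyloxy)-5-bromo-3-methoxyphenyl]acetic acid; 6 (S)-4-benzyloxazolidin-2-one
Product: 8 (S)-3-{2-[2-(allyloxy)-5-bromo-3-methoxyphenyl]acetyl}-4-benzyloxazolidin-2-one, via the mixed pivalic anhydride 7 (not isolated)
Conditions: PivCl, Et3N, THF, −20 °C; then 6, LiCl, rt
Reagents that add atoms: none
Why: N-Acylation of the oxazolidinone through the mixed pivalic anhydride under LiCl/Et3N activation, the standard way to N-arylacetyl imides.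

Step 5
Reactants: 8 (S)-3-{2-[2-(allyloxy)-5-bromo-3-methoxyphenyl]acetyl}-4-benzyloxazolidin-2-one; 9 4-(benzyloxy)-3-methoxybenzaldehyde
Product: 11 (S)-3-{(2R,3S)-2-[2-(allyloxy)-5-bromo-3-methoxyphenyl]-3-[4-(benzyloxy)-3-methoxyphenyl]-3-hydroxypropanoyl}-4-benzyloxazolidin-2-one, via the trimethylsilyl ether 10 (not isolated)
Conditions: MgCl2 (20 mol %), Et3N, TMSCl, EtOAc, rt; then 1 M HCl/THF, 0 °C, brief
Reagents that add atoms: none
Why: Magnesium-halide-catalysed Evans anti-aldol reaction: soft enolisation gives the Mg-chelated Z-enolate, which should add to the non-enolisable aldehyde on the face away from the auxiliary benzyl group with anti topology while silylation of the aldolate releases the catalyst, so that C8 (2R in the imide) and C7 (3S) are both set by the auxiliary.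

Step 6
Reactants: 11 anti-aldol imide
Product: 12 (1S,2S)-2-[2-(allyloxy)-5-bromo-3-methoxyphenyl]-1-[4-(benzyloxy)-3-methoxyphenyl]propane-1,3-diol
Conditions: LiBH4, MeOH (1 equiv), THF, 0 °C
Reagents that add atoms: none
Why: Reductive cleavage of the imide with LiBH4 (hydride attacks the exocyclic carbonyl) should give the primary alcohol and return the auxiliary without touching either stereocentre, the aryl bromide or the allyl ether.

Step 7
Reactants: 12 (1S,2S)-diol
Product: 13 (1S,2S)-2-[2-(allyloxy)-5-bromo-3-methoxyphenyl]-1-[4-(benzyloxy)-3-methoxyphenyl]-3-(TBS-oxy)propan-1-ol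
Conditions: TBSCl, imidazole, CH2Cl2, 0 °C
Reagents that add atoms: tert-butyldimethylsilyl chloride, CC(C)(C)[Si](C)(C)Cl
Why: Chemoselective silylation: the unhindered primary hydroxyl reacts far faster with TBSCl than the secondary benzylic one flanked by two aryl-bearing carbons.

Step 8
Reactants: 13 mono-TBS ether
Product: 14 4-bromo-2-{(1S,2S)-1-[4-(benzyloxy)-3-methoxyphenyl]-1-hydroxy-3-(TBS-oxy)propan-2-yl}-6-methoxyphenol
Conditions: Pd(PPh3)4 (cat.), morpholine, THF, rt
Reagents that add atoms: none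
Why: Tsuji–Trost deallylation: zerovalent palladium ionises the allyl aryl ether and morpholine traps the π-allyl complex, while the electron-rich aryl bromide does not undergo oxidative addition with this catalyst at room temperature.

Step 9
Reactants: 14 phenol carbinol
Product: 15 (2R,3S)-2-[4-(benzyloxy)-3-methoxyphenyl]-5-bromo-7-methoxy-3-[(TBS-oxy)methyl]-2,3-dihydro-1-benzofuran (BF–Br)
Conditions: PPh3, DIAD, THF, 0 °C to rt
Reagents that add atoms: none
Why: Intramolecular Mitsunobu etherification (5-exo-tet): the phenol displaces the phosphonium-activated benzylic oxygen with inversion at C7, which turns the anti 1S,2S arrangement into the trans 2R,3S dihydrobenzofuran, and any ionised pathway would also close to the more stable trans ring.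

Step 10
Reactants: 15 BF–Br; 16 allylboronic acid pinacol ester
Product: 17 3-(BF)prop-1-ene (the 5-allyl dihydrobenzofuran)
Conditions: Pd(dppf)Cl2 (cat.), K2CO3, dioxane/H2O, 85 °C
Reagents that add atoms: none
Why: Suzuki–Miyaura cross-coupling of the aryl bromide with the allylboronate under zerovalent palladium catalysis, a standard route to allylarenes that tolerates silyl and benzyl ethers.

Step 11
Reactants: 17 3-(BF)prop-1-ene; 18 trichloroacetyl chloride
Product: 20 2,2-dichloro-3-(BF-methyl)cyclobutan-1-one (both epimers at the ring carbon), via dichloroketene 19 (not isolated)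
Conditions: Zn–Cu couple, Et2O/DME, rt
Reagents that add atoms: none
Why: Thermal [2+2] cycloaddition of dichloroketene, made in the flask by zinc dechlorination of the acid chloride, to the terminal alkene with the carbonyl carbon bonding to the CH2 terminus; the new ring stereocentre forms as both epimers and becomes prochiral again in step 12.

Step 12
Reactants: 20 2,2-dichloro-3-(BF-methyl)cyclobutan-1-one
Product: 21 3-(BF-methyl)cyclobutan-1-one
Conditions: Zn dust, NH4Cl, MeOH, rt
Reagents that add atoms: none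
Why: Zinc reduction of the α,α-dichloroketone removes both chlorines via the zinc enolate under near-neutral conditions that spare the silyl ether, which restores the local mirror plane through C1 and C3 of the cyclobutanone.

Step 13
Reactants: 21 3-(BF-methyl)cyclobutan-1-one
Product: 22 (4S)-4-(BF-methyl)oxolan-2-one
Conditions: Sc(OTf)3 (10 mol %), C2-symmetric N,N'-dioxide ligand 1,1'-(propane-1,3-diyl)bis[2-[(2,6-diisopropylphenyl)carbamoyl]piperidine 1-oxide] (10 mol %, one enantiomer, chosen to deliver 4S), m-CPBA, Al(OiPr)3, EtOAc, −20 °C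
Reagents that add atoms: m-CPBA, OOC(=O)c1cccc(Cl)c1
Why: Baeyer–Villiger oxidation run as a catalytic desymmetrisation: the Sc(OTf)3–N,N'-dioxide complex binds the ketone, the peracid adds to give the Criegee adduct, and the ring CH2 lying anti-periplanar to the breaking O–O bond migrates from carbon to oxygen with loss of 3-chlorobenzoate, forming the lactone O1–C5 bond. The closest known reaction is the chiral N,N'-dioxide–Sc(OTf)3-catalysed Baeyer–Villiger oxidation of 3-aryl- and 3-benzylcyclobutanones. The γ-butyrolactone is not closed by a cyclisation but arises by one-atom ring expansion of the four-membered ring, driven by release of cyclobutanone strain. The new stereocentre, lactone C4 (S), is fixed only by which of the two CH2 groups (enantiotopic within the ring, since the nearest stereocentre, benzofuran C3, is five bonds from the prochiral carbon) the chiral complex aligns for migration. The step needs enantiotopic-group selectivity and chemoselectivity: both migrations give the same constitution so no regiochemical issue exists, the strained ketone is the only carbonyl and the only peracid-reactive group because the alkene was consumed in step 11, and the low temperature should suppress the uncatalysed background oxidation.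

Step 14
Reactants: 12 (1S,2S)-diol
Product: 23 2-(allyloxy)-5-bromo-1-(DP)-3-methoxybenzene
Conditions: TBSOTf, 2,6-lutidine, CH2Cl2, −78 to 0 °C
Reagents that add atoms: tert-butyldimethylsilyl triflate, CC(C)(C)[Si](C)(C)OS(=O)(=O)C(F)(F)F
Why: Silylation with the silyl triflate and a hindered pyridine base is strong enough to cap the hindered secondary benzylic hydroxyl as well as the primary one.

Step 15
Reactants: 23 2-(allyloxy)-5-bromo-1-(DP)-3-methoxybenzene
Product: 25 [4-(allyloxy)-3-(DP)-5-methoxyphenyl]methanol, via the aryl aldehyde 24 (not isolated)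
Conditions: n-BuLi, THF, −78 °C; DMF, −78 to 0 °C; then MeOH, NaBH4, 0 °C
Reagents that add atoms: N,N-dimethylformamide, CN(C)C=O
Why: Bromine–lithium exchange is faster than any deprotonation at −78 °C, the aryllithium is formylated by DMF (Bouveault reaction), and borohydride reduces the aldehyde released on adding methanol in the same flask.

Step 16
Reactants: 25 [4-(allyloxy)-3-(DP)-5-methoxyphenyl]methanol
Product: 26 2-(allyloxy)-5-(bromomethyl)-1-(DP)-3-methoxybenzene
Conditions: CBr4, PPh3, CH2Cl2, 0 °C; used at once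
Reagents that add atoms: carbon tetrabromide, BrC(Br)(Br)Br
Why: Appel bromination converts the electron-rich benzylic alcohol to the bromide under neutral conditions that leave the silyl ethers and the allyl ether intact.

Step 17
Reactants: 22 (4S)-4-(BF-methyl)oxolan-2-one; 26 2-(allyloxy)-5-(bromomethyl)-1-(DP)-3-methoxybenzene
Product: 27 (3S,4S)-3-[4-(allyloxy)-3-(DP)-5-methoxybenzyl]-4-(BF-methyl)oxolan-2-one
Conditions: LiN(SiMe3)2, THF, −78 °C; then 26, DMPU, −78 to −40 °C
Reagents that add atoms: none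
Why: Alkylation of the lactone lithium enolate with the benzylic bromide: the electrophile approaches the enolate face anti to the C4 substituent, which should give the trans 3S,4S lactone as in classical dibenzylbutyrolactone syntheses.

Step 18
Reactants: 27 fully protected trans lactone
Product: 28 (3S,4S)-3-[3-(DP)-4-hydroxy-5-methoxybenzyl]-4-(BF-methyl)oxolan-2-one
Conditions: Pd(PPh3)4 (cat.), morpholine, THF, rt
Reagents that add atoms: none
Why: Tsuji–Trost deallylation as in step 8; the lactone, the silyl ethers and the benzyl ethers are inert to zerovalent palladium and morpholine at room temperature.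

Step 19
Reactants: 28 ring C phenol
Product: 29 (3S,4S)-3-[3-{(1S,2S)-1-[4-(benzyloxy)-3-methoxyphenyl]-1,3-dihydroxypropan-2-yl}-4-hydroxy-5-methoxybenzyl]-4-{[(2R,3S)-2-[4-(benzyloxy)-3-methoxyphenyl]-3-(hydroxymethyl)-7-methoxy-2,3-dihydro-1-benzofuran-5-yl]methyl}oxolan-2-one
Conditions: TBAF, AcOH, THF, rt
Reagents that add atoms: none
Why: Fluoride-mediated cleavage of the three silyl ethers, buffered with acetic acid so that the lactone is neither opened nor epimerised and no strong acid touches the acid-sensitive ring C/ring D diol.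

Step 20
Reactants: 29 bis(benzyl ether)
Product: 30 CNP0186558.3
Conditions: H2 (1 atm), Pd/C, EtOAc/MeOH, rt
Reagents that add atoms: none
Why: Hydrogenolysis of the two primary benzyl aryl ethers over palladium should be much faster than cleavage of the secondary benzylic C–O bonds at C7 and at benzofuran C2 under neutral conditions, and the absence of acid keeps the open diol arm from cyclising onto the ring C phenol.

**Compound list**

1 | 5-bromo-2-hydroxy-3-methoxybenzaldehyde | COc1cc(Br)cc(C=O)c1O | starting material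
2 | 2-(allyloxy)-5-bromo-3-methoxybenzaldehyde | C=CCOc1c(C=O)cc(Br)cc1OC | intermediate
3 | N-{2-[2-(allyloxy)-5-bromo-3-methoxyphenyl]-1-tosylethenyl}formamide (potassium salt in the flask) | O=CNC(=Cc1cc(Br)cc(OC)c1OCC=C)S(=O)(=O)c1ccc(C)cc1 | intermediate (not isolated)
4 | 2-[2-(allyloxy)-5-bromo-3-methoxyphenyl]acetonitrile | N#CCc1cc(Br)cc(OC)c1OCC=C | intermediate
5 | 2-[2-(allyloxy)-5-bromo-3-methoxyphenyl]acetic acid | OC(=O)Cc1cc(Br)cc(OC)c1OCC=C | intermediate
6 | (S)-4-benzyloxazolidin-2-one | O=C1N[C@@H](Cc2ccccc2)CO1 | starting material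
7 | mixed anhydride of acid 5 with pivalic acid | CC(C)(C)C(=O)OC(=O)Cc1cc(Br)cc(OC)c1OCC=C | intermediate (not isolated)
8 | (S)-3-{2-[2-(allyloxy)-5-bromo-3-methoxyphenyl]acetyl}-4-benzyloxazolidin-2-one | O=C(Cc1cc(Br)cc(OC)c1OCC=C)N1[C@@H](Cc2ccccc2)COC1=O | intermediate
9 | 4-(benzyloxy)-3-methoxybenzaldehyde | COc1cc(C=O)ccc1OCc1ccccc1 | starting material
10 | trimethylsilyl ether of aldol adduct 11 | COc1cc([C@@H](O[Si](C)(C)C)[C@H](C(=O)N2[C@@H](Cc3ccccc3)COC2=O)c2cc(Br)cc(OC)c2OCC=C)ccc1OCc1ccccc1 | intermediate (not isolated)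
11 | (S)-3-{(2R,3S)-2-[2-(allyloxy)-5-bromo-3-methoxyphenyl]-3-[4-(benzyloxy)-3-methoxyphenyl]-3-hydroxypropanoyl}-4-benzyloxazolidin-2-one | COc1cc([C@@H](O)[C@H](C(=O)N2[C@@H](Cc3ccccc3)COC2=O)c2cc(Br)cc(OC)c2OCC=C)ccc1OCc1ccccc1 | intermediate
12 | (1S,2S)-2-[2-(allyloxy)-5-bromo-3-methoxyphenyl]-1-[4-(benzyloxy)-3-methoxyphenyl]propane-1,3-diol | COc1cc([C@@H](O)[C@H](CO)c2cc(Br)cc(OC)c2OCC=C)ccc1OCc1ccccc1 | intermediate
13 | (1S,2S)-2-[2-(allyloxy)-5-bromo-3-methoxyphenyl]-1-[4-(benzyloxy)-3-methoxyphenyl]-3-(TBS-oxy)propan-1-ol | COc1cc([C@@H](O)[C@H](CO[Si](C)(C)C(C)(C)C)c2cc(Br)cc(OC)c2OCC=C)ccc1OCc1ccccc1 | intermediate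
14 | 4-bromo-2-{(1S,2S)-1-[4-(benzyloxy)-3-methoxyphenyl]-1-hydroxy-3-(TBS-oxy)propan-2-yl}-6-methoxyphenol | COc1cc([C@@H](O)[C@H](CO[Si](C)(C)C(C)(C)C)c2cc(Br)cc(OC)c2O)ccc1OCc1ccccc1 | intermediate
15 | (2R,3S)-2-[4-(benzyloxy)-3-methoxyphenyl]-5-bromo-7-methoxy-3-[(TBS-oxy)methyl]-2,3-dihydro-1-benzofuran | Brc1cc(OC)c2c(c1)[C@@H](CO[Si](C)(C)C(C)(C)C)[C@H](c1ccc(OCc3ccccc3)c(OC)c1)O2 | intermediate
16 | allylboronic acid pinacol ester | C=CCB1OC(C)(C)C(C)(C)O1 | starting material
17 | (2R,3S)-5-allyl-2-[4-(benzyloxy)-3-methoxyphenyl]-7-methoxy-3-[(TBS-oxy)methyl]-2,3-dihydro-1-benzofuran | C=CCc1cc(OC)c2c(c1)[C@@H](CO[Si](C)(C)C(C)(C)C)[C@H](c1ccc(OCc3ccccc3)c(OC)c1)O2 | intermediate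
18 | trichloroacetyl chloride | O=C(Cl)C(Cl)(Cl)Cl | starting material
19 | dichloroketene | O=C=C(Cl)Cl | intermediate (not isolated)
20 | 2,2-dichloro-3-{[(2R,3S)-2-[4-(benzyloxy)-3-methoxyphenyl]-7-methoxy-3-[(TBS-oxy)methyl]-2,3-dihydro-1-benzofuran-5-yl]methyl}cyclobutan-1-one, both epimers at cyclobutane C3 | O=C1CC(Cc2cc(OC)c3c(c2)[C@@H](CO[Si](C)(C)C(C)(C)C)[C@H](c2ccc(OCc4ccccc4)c(OC)c2)O3)C1(Cl)Cl | intermediate
21 | 3-{[(2R,3S)-2-[4-(benzyloxy)-3-methoxyphenyl]-7-methoxy-3-[(TBS-oxy)methyl]-2,3-dihydro-1-benzofuran-5-yl]methyl}cyclobutan-1-one | O=C1CC(C1)Cc1cc(OC)c2c(c1)[C@@H](CO[Si](C)(C)C(C)(C)C)[C@H](c1ccc(OCc3ccccc3)c(OC)c1)O2 | intermediate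
22 | (4S)-4-{[(2R,3S)-2-[4-(benzyloxy)-3-methoxyphenyl]-7-methoxy-3-[(TBS-oxy)methyl]-2,3-dihydro-1-benzofuran-5-yl]methyl}oxolan-2-one | O=C1OC[C@H](C1)Cc1cc(OC)c2c(c1)[C@@H](CO[Si](C)(C)C(C)(C)C)[C@H](c1ccc(OCc3ccccc3)c(OC)c1)O2 | intermediate
23 | 2-(allyloxy)-5-bromo-1-{(1S,2S)-1-[4-(benzyloxy)-3-methoxyphenyl]-1,3-bis(TBS-oxy)propan-2-yl}-3-methoxybenzene | COc1cc([C@@H](O[Si](C)(C)C(C)(C)C)[C@H](CO[Si](C)(C)C(C)(C)C)c2cc(Br)cc(OC)c2OCC=C)ccc1OCc1ccccc1 | intermediate
24 | 4-(allyloxy)-3-{(1S,2S)-1-[4-(benzyloxy)-3-methoxyphenyl]-1,3-bis(TBS-oxy)propan-2-yl}-5-methoxybenzaldehyde | COc1cc([C@@H](O[Si](C)(C)C(C)(C)C)[C@H](CO[Si](C)(C)C(C)(C)C)c2cc(C=O)cc(OC)c2OCC=C)ccc1OCc1ccccc1 | intermediate (not isolated)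
25 | [4-(allyloxy)-3-{(1S,2S)-1-[4-(benzyloxy)-3-methoxyphenyl]-1,3-bis(TBS-oxy)propan-2-yl}-5-methoxyphenyl]methanol | COc1cc([C@@H](O[Si](C)(C)C(C)(C)C)[C@H](CO[Si](C)(C)C(C)(C)C)c2cc(CO)cc(OC)c2OCC=C)ccc1OCc1ccccc1 | intermediate
26 | 2-(allyloxy)-5-(bromomethyl)-1-{(1S,2S)-1-[4-(benzyloxy)-3-methoxyphenyl]-1,3-bis(TBS-oxy)propan-2-yl}-3-methoxybenzene | COc1cc([C@@H](O[Si](C)(C)C(C)(C)C)[C@H](CO[Si](C)(C)C(C)(C)C)c2cc(CBr)cc(OC)c2OCC=C)ccc1OCc1ccccc1 | intermediate
27 | (3S,4S)-3-[4-(allyloxy)-3-(DP)-5-methoxybenzyl]-4-(BF-methyl)oxolan-2-one | COc1cc([C@@H](O[Si](C)(C)C(C)(C)C)[C@H](CO[Si](C)(C)C(C)(C)C)c2cc(C[C@@H]3C(=O)OC[C@H]3Cc3cc(OC)c4c(c3)[C@@H](CO[Si](C)(C)C(C)(C)C)[C@H](c3ccc(OCc5ccccc5)c(OC)c3)O4)cc(OC)c2OCC=C)ccc1OCc1ccccc1 | intermediate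
28 | (3S,4S)-3-[3-(DP)-4-hydroxy-5-methoxybenzyl]-4-(BF-methyl)oxolan-2-one | COc1cc([C@@H](O[Si](C)(C)C(C)(C)C)[C@H](CO[Si](C)(C)C(C)(C)C)c2cc(C[C@@H]3C(=O)OC[C@H]3Cc3cc(OC)c4c(c3)[C@@H](CO[Si](C)(C)C(C)(C)C)[C@H](c3ccc(OCc5ccccc5)c(OC)c3)O4)cc(OC)c2O)ccc1OCc1ccccc1 | intermediate
29 | (3S,4S)-3-[3-{(1S,2S)-1-[4-(benzyloxy)-3-methoxyphenyl]-1,3-dihydroxypropan-2-yl}-4-hydroxy-5-methoxybenzyl]-4-{[(2R,3S)-2-[4-(benzyloxy)-3-methoxyphenyl]-3-(hydroxymethyl)-7-methoxy-2,3-dihydro-1-benzofuran-5-yl]methyl}oxolan-2-one | COc1cc([C@@H](O)[C@H](CO)c2cc(C[C@@H]3C(=O)OC[C@H]3Cc3cc(OC)c4c(c3)[C@@H](CO)[C@H](c3ccc(OCc5ccccc5)c(OC)c3)O4)cc(OC)c2O)ccc1OCc1ccccc1 | intermediate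
30 | CNP0186558.3: (3S,4S)-3-[3-{(1S,2S)-1,3-dihydroxy-1-(4-hydroxy-3-methoxyphenyl)propan-2-yl}-4-hydroxy-5-methoxybenzyl]-4-{[(2R,3S)-2-(4-hydroxy-3-methoxyphenyl)-3-(hydroxymethyl)-7-methoxy-2,3-dihydro-1-benzofuran-5-yl]methyl}oxolan-2-one | COc1cc([C@@H](O)[C@H](CO)c2cc(C[C@@H]3C(=O)OC[C@H]3Cc3cc(OC)c4c(c3)[C@@H](CO)[C@H](c3ccc(O)c(OC)c3)O4)cc(OC)c2O)ccc1O | target

**Step count and risks**

Total step count: 20. Longest linear sequence: 17 steps (steps 1 to 13, then 17 to 20); the ring C/ring D branch (steps 14 to 16) leaves the main line at diol 12.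

Steps most likely to fail:

1. Step 13. The catalyst may discriminate poorly between the two α-methylene groups, since 3-benzyl-type cyclobutanones are the less selective class, or uncatalysed peracid oxidation may compete. Either would co-produce the C4 epimer, which would travel on as a hard-to-separate diastereomer. Fallback: starting from cyclobutanone 21, the ketone is deprotonated enantioselectively with a chiral lithium amide, LiN[(R)-CH(CH3)Ph]2 (antipode if a model ketone shows the opposite sense), in THF at −100 °C with Et3SiCl present, giving the triethylsilyl enol ether F1. Ozonolysis of its double bond (O3, CH2Cl2/MeOH, −78 °C), then NaBH4 and mildly acidic work-up, should give the hydroxy acid, which lactonises to 22, where the route is rejoined.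

2. Step 5. Reversible aldol addition and silylation under the magnesium conditions may erode the anti selectivity, and the arylacetyl imide may lose the auxiliary by ketene formation or the adduct may dehydrate. Fallback: starting from imide 8, the dibutylboron Z-enolate F2 is preformed (Bu2BOTf, i-Pr2NEt, CH2Cl2, −78 °C) and added to aldehyde 9 precomplexed with Et2AlCl. Addition through an open transition state on the chelated enolate face should give the same anti adduct 11 after buffered H2O2 work-up, where the route is rejoined.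

3. Step 11. The ZnCl2 and acid chloride in the medium may ionise the benzylic aryl ether of the dihydrobenzofuran or acylate the electron-rich rings, and the unactivated allyl group may add the ketene too slowly to outrun ketene oligomerisation. Fallback: starting from aryl bromide 15, a nickel-catalysed reductive cross-electrophile coupling with commercial 3-(bromomethyl)cyclobutan-1-one (O=C1CC(CBr)C1) is used: NiBr2(dme), 4,4'-di-tert-butyl-2,2'-bipyridine, Zn dust, NaI, DMA, 60 °C. It forms the aryl–CH2 bond and should give cyclobutanone 21 directly, bypassing steps 10 to 12; no new compound is made on the way (F0).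

**Further compounds**

F1 | step 13 | triethyl{[(3S)-3-{[(2R,3S)-2-[4-(benzyloxy)-3-methoxyphenyl]-7-methoxy-3-[(TBS-oxy)methyl]-2,3-dihydro-1-benzofuran-5-yl]methyl}cyclobut-1-en-1-yl]oxy}silane | CC[Si](CC)(CC)OC1=C[C@H](C1)Cc1cc(OC)c2c(c1)[C@@H](CO[Si](C)(C)C(C)(C)C)[C@H](c1ccc(OCc3ccccc3)c(OC)c1)O2
F2 | step 5 | dibutylboron Z-enolate of imide 8 | CCCCB(CCCC)O/C(=C\c1cc(Br)cc(OC)c1OCC=C)N1[C@@H](Cc2ccccc2)COC1=O
F0 | step 11 | none | none
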